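Its constants belong to no real substance, and the outcome is calculated.

A charge of 0.50 M solid substrate has to enter solution before reagent and catalyst can turn it into product.

solid substrate 0.50 M; reagent 1.50 equiv; catalyst 2 mol%; time 3.0 h

    starting material + reagent + catalyst ⇌ product + catalyst, rate k1*[starting material]*[reagent]*[catalyst] forward; the back reaction follows from the equilibrium constant (K1 = 3.8 L mol⁻¹, k1 = 1.09 L² mol⁻² min⁻¹)
    solid substrate ⇌ starting material, rate k2*(cs2 - [starting material]) while solid is left; crystals form when [starting material] > cs2 (cs2 = 0.20 M, k2 = 0.0187 min⁻¹)

- solid substrate is a solid; its amount is given per volume of the solution
- at the start none of the solid substrate is in solution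
- run time (flask): 3.0 h

* product at 3.0 h, in percent of the solid substrate charged
* the change that raises the amount of product at 3.0 h, in percent of the solid substrate charged most ("none" if none brings more than 2 percentage points) (Monday's / Tuesday's / Wednesday's / Thursday's / none)
* amount of product at 3.0 h, in percent of the solid substrate charged, after Wednesday's

- Monday's: doubling the solubility in step 2, all else as stated
- Tuesday's: doubling the dissolution coefficient of step 2, all else as stated
- Wednesday's: doubling the amount of catalyst, all else as stated
- Thursday's: doubling the amount of reagent, all else as stated

Two chemists disagree about this flask. The first takes dissolution as the rate-limiting step: whatever dissolves reacts at once and the solution stays nearly empty. Step 2 can then deliver 135% of the charge by 3.0 h, more than the whole charge. Equilibrium at the starting reagent, product to starting material 2.9 to one, caps product at 74.4%.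

The second makes the forecast: 25.3% product, Monday's as the best change and 35% after Wednesday's. Its ground is that “the rate depends on both dissolution and reaction”.

My own reckoning compares rates at one moment. Dissolved starting material is used with the pseudo-first-order constant k1[reagent][catalyst], 0.00818 min⁻¹ at the start. The gap to saturation closes with 0.0187 min⁻¹. Their quotient is 2.29, the supply ratio, dissolution coefficient over pseudo-first-order constant. It stands above one, so starting material builds up in solution. Balancing the two rates at the starting reagent puts [starting material] at the ratio over one plus the ratio, 69.6% of saturation. Forward reaction at that level for 3.0 h gives 41.0% of the charge. That leaves out the filling period and the back reaction, and it stands above the forecast, but below the first chemist's cap.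

The simulation gives 25.2% product, Monday's as the best change with 20 percentage points, and 35.3% after Wednesday's.

The second chemist's picture stands: in this flask [starting material] read 65.8% of saturation at 1.50 h, neither empty nor full. Starting material in this flask was made 2.12 times faster than used, each step taken net, at 0.951 h and 1.23 times at 3.00 h. By the balance above, the first chemist's nearly empty solution belongs to a supply ratio well below one. In the neighbour flask with 0.12 M solid substrate the ratio is 39.7, far higher. There, at 3.00 h, solid substrate stood at 0%, starting material at 93.3% and product at 6.69%.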